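**Plan**
- Retrosynthesis first cuts the late O–C bonds (the 4'-O acetal, O3–CH3, C3–O and O7–prenyl), which leaves a 3-unsubstituted 7-hydroxyflavone.
- Ring C is then cut at C4a–C4, C4–C3 and O1–C2. C4 is a ketone carbon lodged between C4a of ring A and C3, so it is traced back to CO placed between an aryl iodide (C4a–I) and a terminal arylacetylene whose two sp carbons are C3 and C2 and whose aryl group is ring B. O1 is the phenol ortho to that iodide.
- Forward, ring A is prepared as 4-iodo-2,5-dimethoxyresorcinol (five steps from 5-methoxyresorcinol, two directed ortho-metalations) and ring B as MOM-protected 4-ethynylguaiacol (two steps from vanillin).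
- The two arenes and CO are joined and ring C, the only ring made, closes in the same flask. The second phenol of the resorcinol is a spectator and emerges as the free 7-OH.
- The 7-OH is prenylated, C3 is hydroxylated by lithiation–borylation–oxidation and methylated, and the MOM group is removed.
- Stereochemistry: the target has no stereocentre and no stereogenic double bond, so nothing has to be set.

Key step: step 8

**Route**

Step 1
Reactants: 1 5-methoxyresorcinol (5-methoxybenzene-1,3-diol)
Product: 2 1-methoxy-3,5-bis(methoxymethoxy)benzene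
Conditions: MOMCl, i-Pr2NEt, CH2Cl2, 0 °C → rt
Reagents that add atoms: chloromethyl methyl ether (MOMCl), COCCl
Why: Williamson-type O-alkylation of both phenols by the reactive α-chloro ether under amine base should give the bis-acetal cleanly, since no other nucleophilic site is present.

Step 2
Reactants: 2 1-methoxy-3,5-bis(methoxymethoxy)benzene
Product: 5 4-methoxy-2,6-bis(methoxymethoxy)phenol, via aryllithium 3 (not isolated), via dimethyl arylboronate 4 (not isolated)
Conditions: n-BuLi, THF, 0 °C; B(OMe)3, −78 °C → rt; 30 % H2O2, aq NaHCO3, 0 °C → rt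
Reagents that add atoms: hydrogen peroxide, OO
Why: Directed ortho-metalation should take place at C2, because that proton lies between two chelating MOM ethers and is more acidic than the two protons flanked by one MOM ether and the methoxy group, and borylation followed by peroxide oxidation (1,2-aryl shift from boron to oxygen) then turns the aryllithium into the phenol.

Step 3
Reactants: 5 4-methoxy-2,6-bis(methoxymethoxy)phenol
Product: 6 2,5-dimethoxy-1,3-bis(methoxymethoxy)benzene
Conditions: MeI, K2CO3, acetone, reflux
Reagents that add atoms: iodomethane, CI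
Why: Williamson ether synthesis, in which the small electrophile should reach the phenoxide oxygen between the two MOM ethers without difficulty.

Step 4
Reactants: 6 2,5-dimethoxy-1,3-bis(methoxymethoxy)benzene
Product: 8 2-iodo-1,4-dimethoxy-3,5-bis(methoxymethoxy)benzene, via aryllithium 7 (not isolated)
Conditions: n-BuLi, THF, 0 °C; I2, −78 °C → rt
Reagents that add atoms: iodine, II
Why: Directed ortho-metalation can occur only at the two equivalent ring positions, each flanked by a MOM ether and a methoxy group, so a single aryllithium should form and be trapped by iodine (lithiation–iodination).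

Step 5
Reactants: 8 2-iodo-1,4-dimethoxy-3,5-bis(methoxymethoxy)benzene
Product: 9 4-iodo-2,5-dimethoxybenzene-1,3-diol
Conditions: HCl (2 M in MeOH), rt
Reagents that add atoms: none
Why: Acid-catalysed acetal cleavage (transacetalisation to methanol) frees both phenols, and dilute acid at room temperature in a large excess of methanol, which traps the methoxymethyl cation, should spare the C–I bond and the activated free ring position.

Step 6
Reactants: 10 vanillin (4-hydroxy-3-methoxybenzaldehyde)
Product: 11 3-methoxy-4-(methoxymethoxy)benzaldehyde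
Conditions: MOMCl, i-Pr2NEt, CH2Cl2, 0 °C → rt
Reagents that add atoms: chloromethyl methyl ether (MOMCl), COCCl
Why: Williamson-type O-alkylation of the phenol with the α-chloro ether under amine base is fast and leaves the aldehyde untouched.

Step 7
Reactants: 11 3-methoxy-4-(methoxymethoxy)benzaldehyde
Product: 12 4-ethynyl-2-methoxy-1-(methoxymethoxy)benzene
Conditions: Ohira–Bestmann reagent, K2CO3, MeOH, rt
Reagents that add atoms: dimethyl (1-diazo-2-oxopropyl)phosphonate, CC(=O)C(=[N+]=[N-])P(=O)(OC)OC
Why: Seyferth–Gilbert homologation in the Ohira–Bestmann variant, in which methanolysis of the acetyl group releases the diazomethylphosphonate anion, this adds to the aldehyde and eliminates dimethyl phosphate, and loss of N2 with 1,2-hydrogen shift of the alkylidene carbene gives the terminal alkyne under conditions to which the aryl MOM ether is inert.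

Step 8
Reactants: 9 4-iodo-2,5-dimethoxybenzene-1,3-diol; 12 4-ethynyl-2-methoxy-1-(methoxymethoxy)benzene; 13 carbon monoxide
Product: 16 7-hydroxy-5,8-dimethoxy-2-[3-methoxy-4-(methoxymethoxy)phenyl]-4H-chromen-4-one, via ynone 14 (not isolated), via enaminone 15 (not isolated)
Conditions: PdCl2(PPh3)2 (5 mol %), CuI (2 mol %), CO (1 atm), Et2NH/THF, rt → 50 °C
Reagents that add atoms: none
Why: Zerovalent palladium, formed in the flask from PdCl2(PPh3)2, inserts into the C–I bond of 9, CO insertion gives the aroyl–palladium species, and transmetalation from the copper acetylide of 12 followed by reductive elimination forms C4a–C4 and C4–C3 in ynone 14. Diethylamine then adds to the ynone to give enaminone 15, and the phenol ortho to the new ketone attacks the β-carbon and expels the amine, which forms O1–C2. The closest known reaction type is the Pd-catalysed carbonylative Sonogashira coupling of 2-iodophenols with terminal arylacetylenes run in a secondary amine, which gives flavones in one flask. Ring C closes in a net 6-endo-dig mode by addition–elimination at the alkyne β-carbon, and no stereocentre is created. Carbonylation has to outrun direct alkynylation, which the CO atmosphere and the electron-rich, doubly ortho-oxygenated aryl–palladium (fast acyl formation) should secure, and 6-endo closure has to beat 5-exo closure to the aurone, which the amine relay through 15 enforces because the phenol can only displace the amine at C2. Of the two phenols only the one ortho to iodine can reach the ynone, so the other should emerge untouched as the 7-OH.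

Step 9
Reactants: 16 7-hydroxy-5,8-dimethoxy-2-[3-methoxy-4-(methoxymethoxy)phenyl]-4H-chromen-4-one
Product: 17 5,8-dimethoxy-2-[3-methoxy-4-(methoxymethoxy)phenyl]-7-[(3-methylbut-2-en-1-yl)oxy]-4H-chromen-4-one
Conditions: prenyl bromide, K2CO3, acetone, reflux
Reagents that add atoms: 1-bromo-3-methylbut-2-ene (prenyl bromide), CC(C)=CCBr
Why: Williamson ether synthesis, in which the single free hydroxyl, the acidic 7-OH para to the pyranone carbonyl, should be alkylated on oxygen by the primary allylic bromide in an SN2 reaction under conditions to which the MOM acetal and the flavone are inert.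

Step 10
Reactants: 17 5,8-dimethoxy-2-[3-methoxy-4-(methoxymethoxy)phenyl]-7-[(3-methylbut-2-en-1-yl)oxy]-4H-chromen-4-one
Product: 20 3-hydroxy-5,8-dimethoxy-2-[3-methoxy-4-(methoxymethoxy)phenyl]-7-[(3-methylbut-2-en-1-yl)oxy]-4H-chromen-4-one, via 3-lithioflavone 18 (not isolated), via dimethyl flavon-3-ylboronate 19 (not isolated)
Conditions: LiN(i-Pr)2, THF, −78 °C; B(OMe)3, −78 → 0 °C; 30 % H2O2, aq NaHCO3, 0 °C → rt
Reagents that add atoms: hydrogen peroxide, OO
Why: Lithiation of flavones at C3 by a lithium amide at −78 °C is known chemistry (the C3–H is flanked by the C4 carbonyl and the enol-ether carbon C2), the 3-lithio species is trapped by trimethyl borate, and buffered peroxide oxidation of the alkenyl boronate (lithiation–borylation–oxidation) should give the flavonol without epoxidising the prenyl olefin.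

Step 11
Reactants: 20 3-hydroxy-5,8-dimethoxy-2-[3-methoxy-4-(methoxymethoxy)phenyl]-7-[(3-methylbut-2-en-1-yl)oxy]-4H-chromen-4-one
Product: 21 3,5,8-trimethoxy-2-[3-methoxy-4-(methoxymethoxy)phenyl]-7-[(3-methylbut-2-en-1-yl)oxy]-4H-chromen-4-one
Conditions: MeI, K2CO3, acetone, reflux
Reagents that add atoms: iodomethane, CI
Why: Williamson ether synthesis, in which the flavonol 3-OH is the only acidic site and its potassium salt should be methylated on oxygen while the prenyl ether and the MOM acetal are stable to the mild base.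

Step 12
Reactants: 21 3,5,8-trimethoxy-2-[3-methoxy-4-(methoxymethoxy)phenyl]-7-[(3-methylbut-2-en-1-yl)oxy]-4H-chromen-4-one
Product: 22 4'-hydroxy-3,5,8,3'-tetramethoxy-7-prenyloxyflavone, i.e. 2-(4-hydroxy-3-methoxyphenyl)-3,5,8-trimethoxy-7-[(3-methylbut-2-en-1-yl)oxy]-4H-chromen-4-one
Conditions: HCl (1 M in MeOH), 0 °C → rt
Reagents that add atoms: none
Why: Acid-catalysed acetal methanolysis, in which the MOM acetal ionises to an oxocarbenium ion far more readily than the allylic aryl ether ionises, so dilute methanolic acid at or below room temperature, stopped at full conversion, should free the 4'-OH and leave the 7-O-prenyl ether.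

**Compound list**

1 | 5-methoxyresorcinol (5-methoxybenzene-1,3-diol) | COc1cc(O)cc(O)c1 | starting material
2 | 1-methoxy-3,5-bis(methoxymethoxy)benzene | COCOc1cc(OC)cc(OCOC)c1 | intermediate
3 | [4-methoxy-2,6-bis(methoxymethoxy)phenyl]lithium | [Li]c1c(OCOC)cc(OC)cc1OCOC | intermediate
4 | dimethyl [4-methoxy-2,6-bis(methoxymethoxy)phenyl]boronate | COB(OC)c1c(OCOC)cc(OC)cc1OCOC | intermediate
5 | 4-methoxy-2,6-bis(methoxymethoxy)phenol | COCOc1cc(OC)cc(OCOC)c1O | intermediate
6 | 2,5-dimethoxy-1,3-bis(methoxymethoxy)benzene | COCOc1cc(OC)cc(OCOC)c1OC | intermediate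
7 | [3,6-dimethoxy-2,4-bis(methoxymethoxy)phenyl]lithium | [Li]c1c(OCOC)c(OC)c(OCOC)cc1OC | intermediate
8 | 2-iodo-1,4-dimethoxy-3,5-bis(methoxymethoxy)benzene | COCOc1cc(OC)c(I)c(OCOC)c1OC | intermediate
9 | 4-iodo-2,5-dimethoxybenzene-1,3-diol | COc1cc(O)c(OC)c(O)c1I | intermediate
10 | vanillin (4-hydroxy-3-methoxybenzaldehyde) | COc1cc(C=O)ccc1O | starting material
11 | 3-methoxy-4-(methoxymethoxy)benzaldehyde | COCOc1ccc(C=O)cc1OC | intermediate
12 | 4-ethynyl-2-methoxy-1-(methoxymethoxy)benzene | C#Cc1ccc(OCOC)c(OC)c1 | intermediate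
13 | carbon monoxide | [C-]#[O+] | starting material
14 | 1-(2,4-dihydroxy-3,6-dimethoxyphenyl)-3-[3-methoxy-4-(methoxymethoxy)phenyl]prop-2-yn-1-one | COCOc1ccc(C#CC(=O)c2c(OC)cc(O)c(OC)c2O)cc1OC | intermediate
15 | (E)-3-(diethylamino)-1-(2,4-dihydroxy-3,6-dimethoxyphenyl)-3-[3-methoxy-4-(methoxymethoxy)phenyl]prop-2-en-1-one (E geometry expected for a tertiary enaminone and lost on ring closure) | CCN(CC)/C(=C/C(=O)c1c(OC)cc(O)c(OC)c1O)c1ccc(OCOC)c(OC)c1 | intermediate
16 | 7-hydroxy-5,8-dimethoxy-2-[3-methoxy-4-(methoxymethoxy)phenyl]-4H-chromen-4-one | COCOc1ccc(-c2cc(=O)c3c(OC)cc(O)c(OC)c3o2)cc1OC | intermediate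
17 | 5,8-dimethoxy-2-[3-methoxy-4-(methoxymethoxy)phenyl]-7-[(3-methylbut-2-en-1-yl)oxy]-4H-chromen-4-one | COCOc1ccc(-c2cc(=O)c3c(OC)cc(OCC=C(C)C)c(OC)c3o2)cc1OC | intermediate
18 | {5,8-dimethoxy-2-[3-methoxy-4-(methoxymethoxy)phenyl]-7-[(3-methylbut-2-en-1-yl)oxy]-4-oxo-4H-chromen-3-yl}lithium | COCOc1ccc(-c2oc3c(OC)c(OCC=C(C)C)cc(OC)c3c(=O)c2[Li])cc1OC | intermediate
19 | dimethyl {5,8-dimethoxy-2-[3-methoxy-4-(methoxymethoxy)phenyl]-7-[(3-methylbut-2-en-1-yl)oxy]-4-oxo-4H-chromen-3-yl}boronate | COCOc1ccc(-c2oc3c(OC)c(OCC=C(C)C)cc(OC)c3c(=O)c2B(OC)OC)cc1OC | intermediate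
20 | 3-hydroxy-5,8-dimethoxy-2-[3-methoxy-4-(methoxymethoxy)phenyl]-7-[(3-methylbut-2-en-1-yl)oxy]-4H-chromen-4-one | COCOc1ccc(-c2oc3c(OC)c(OCC=C(C)C)cc(OC)c3c(=O)c2O)cc1OC | intermediate
21 | 3,5,8-trimethoxy-2-[3-methoxy-4-(methoxymethoxy)phenyl]-7-[(3-methylbut-2-en-1-yl)oxy]-4H-chromen-4-one | COCOc1ccc(-c2oc3c(OC)c(OCC=C(C)C)cc(OC)c3c(=O)c2OC)cc1OC | intermediate
22 | 4'-hydroxy-3,5,8,3'-tetramethoxy-7-prenyloxyflavone | COc1cc(-c2oc3c(OC)c(OCC=C(C)C)cc(OC)c3c(=O)c2OC)ccc1O | target

**Step count and risks**

Total step count: 12. Longest linear sequence: 10 steps (steps 1–5, then 8–12); steps 6 and 7 form the second branch.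

Steps most likely to fail:

1. Step 8. Direct alkynylation of the aryl–palladium may run ahead of CO insertion and lead on to a benzofuran by attack of the phenol on the arylalkyne. The aroyl–palladium may also be captured by phenoxide or amine, oxidative addition into the hindered, electron-rich C–I bond may be slow, and some 5-exo closure may occur. The fallback delivers the C4 carbonyl as a preformed acyl electrophile instead of CO; it sets out from 9 and 12 and returns at 16. Alkyne 12 is deprotonated with n-BuLi (THF, −78 °C) and acylated with N-methoxy-N-methylcarbamoyl chloride to give the Weinreb amide N-methoxy-N-methyl-3-[3-methoxy-4-(methoxymethoxy)phenyl]prop-2-ynamide F1. Iodoresorcinol 9 is deprotonated twice with MeMgCl in THF containing LiCl (−20 °C), and iodine–magnesium exchange with i-PrMgCl (rt) should give the triply magnesiated arene [2,4-bis(chloromagnesiooxy)-3,6-dimethoxyphenyl]magnesium chloride F2. F2 is acylated by F1, aqueous NH4Cl should release ynone 14, now isolated, and Et2NH in EtOH at 50 °C should close it through enaminone 15 to flavone 16.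

2. Step 10. The 3-lithiated pyranone may open by β-elimination of the O1 phenoxide if it warms, lithiation may be incomplete, and the α-boryl enone may protodeboronate before oxygen transfer. The fallback oxygenates C3 electrophilically before the prenyl olefin is present; it sets out from 16 and returns at 21. The 7-OH of 16 is benzylated (BnBr, K2CO3, DMF) to 7-(benzyloxy)-5,8-dimethoxy-2-[3-methoxy-4-(methoxymethoxy)phenyl]-4H-chromen-4-one F3. Dimethyldioxirane in acetone/CH2Cl2 at 0 °C should epoxidise the C2=C3 bond to the racemic, cis-fused 2,3-epoxide 4-(benzyloxy)-3,6-dimethoxy-1a-[3-methoxy-4-(methoxymethoxy)phenyl]-1a,7a-dihydro-7H-oxireno[2,3-b]chromen-7-one F4. A trace of p-TsOH should open it to the flavonol 7-(benzyloxy)-3-hydroxy-5,8-dimethoxy-2-[3-methoxy-4-(methoxymethoxy)phenyl]-4H-chromen-4-one F5. Methylation (MeI, K2CO3, acetone) gives 7-(benzyloxy)-3,5,8-trimethoxy-2-[3-methoxy-4-(methoxymethoxy)phenyl]-4H-chromen-4-one F6. Hydrogenolysis (H2, Pd/C, EtOAc) gives 7-hydroxy-3,5,8-trimethoxy-2-[3-methoxy-4-(methoxymethoxy)phenyl]-4H-chromen-4-one F7, and prenylation under the conditions of step 9 gives 21.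

3. Step 12. While the acetal is cleaved, the allylic aryl ether may ionise as well (loss of the prenyl group) or the olefin may add methanol or HCl. The fallback replaces chemoselective deprotection by chemoselective alkylation; it sets out from 21 and returns at 22. Warm methanolic HCl (60 °C) removes both the MOM and the prenyl group, methanol trapping the prenyl cation, to give 7-hydroxy-2-(4-hydroxy-3-methoxyphenyl)-3,5,8-trimethoxy-4H-chromen-4-one F8. One equivalent each of K2CO3 and prenyl bromide (DMF, 0 °C → rt) should then alkylate only the 7-OH, since this vinylogous acid para to the pyranone carbonyl is clearly more acidic than the guaiacol-type 4'-OH on the twisted ring B, and this gives 22.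

**Further compounds**

F1 | step 8 | N-methoxy-N-methyl-3-[3-methoxy-4-(methoxymethoxy)phenyl]prop-2-ynamide | CON(C)C(=O)C#Cc1ccc(OCOC)c(OC)c1
F2 | step 8 | [2,4-bis(chloromagnesiooxy)-3,6-dimethoxyphenyl]magnesium chloride | COc1cc(O[Mg]Cl)c(OC)c(O[Mg]Cl)c1[Mg]Cl
F3 | step 10 | 7-(benzyloxy)-5,8-dimethoxy-2-[3-methoxy-4-(methoxymethoxy)phenyl]-4H-chromen-4-one | COCOc1ccc(-c2cc(=O)c3c(OC)cc(OCc4ccccc4)c(OC)c3o2)cc1OC
F4 | step 10 | 4-(benzyloxy)-3,6-dimethoxy-1a-[3-methoxy-4-(methoxymethoxy)phenyl]-1a,7a-dihydro-7H-oxireno[2,3-b]chromen-7-one (racemic, cis-fused, one enantiomer drawn) | O1[C@@H]2C(=O)c3c(OC)cc(OCc4ccccc4)c(OC)c3O[C@]12c1ccc(OCOC)c(OC)c1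
F5 | step 10 | 7-(benzyloxy)-3-hydroxy-5,8-dimethoxy-2-[3-methoxy-4-(methoxymethoxy)phenyl]-4H-chromen-4-one | COCOc1ccc(-c2oc3c(OC)c(OCc4ccccc4)cc(OC)c3c(=O)c2O)cc1OC
F6 | step 10 | 7-(benzyloxy)-3,5,8-trimethoxy-2-[3-methoxy-4-(methoxymethoxy)phenyl]-4H-chromen-4-one | COCOc1ccc(-c2oc3c(OC)c(OCc4ccccc4)cc(OC)c3c(=O)c2OC)cc1OC
F7 | step 10 | 7-hydroxy-3,5,8-trimethoxy-2-[3-methoxy-4-(methoxymethoxy)phenyl]-4H-chromen-4-one | COCOc1ccc(-c2oc3c(OC)c(O)cc(OC)c3c(=O)c2OC)cc1OC
F8 | step 12 | 7-hydroxy-2-(4-hydroxy-3-methoxyphenyl)-3,5,8-trimethoxy-4H-chromen-4-one | COc1cc(-c2oc3c(OC)c(O)cc(OC)c3c(=O)c2OC)ccc1O
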